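**Plan**
- Retrosynthesis: the C1' carboxyl is closed onto O7 as a lactone, and ring D is then cut at C1'–C2', C3'–C4' and C5'–C6' into three alkynes. Further cuts are C8–C(sp), O7–acyl, C8–I, and O1–C2 and Cα–Cβ of the flavone.
- Enabling feature: ring D carries substituents on four neighbouring carbons, and each can be tethered. The C1' carboxyl becomes a lactone to O7 of ring A, C2' is bonded to C8, and the C3' and C4' oxygens share one silicon atom, so one triyne gives ring D with preset regiochemistry.
- Forward: ring C is closed on a chalcone built from the ring A acetophenone and the ring B aldehyde. C8 is then iodinated, O7 acylated with a silyl-capped propiolate and C8 alkynylated with a bis(ynol) silyl ether.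
- Ring D, the lactone ring and the 1,3,2-dioxasilole ring then close in one cyclotrimerisation; C–Si cleavage, demethylation with O–Si cleavage, and lactone hydrolysis finish the route.
- Stereochemistry: the target has no stereocentre, and the E-alkene of the chalcone is consumed in ring C formation.

Key step: step 9

Assumption: the given structure carries no stereodescriptor, so the hindered C8–C2' biaryl axis is treated as undefined and is not controlled.

Locants: flavone atoms are O1 to C8a, and ring B is the aryl group on C2. Ring D is the benzoic acid ring: C1' bears the carboxyl carbon, C2' is bonded to C8, C3' and C4' bear oxygen, and C5' and C6' are CH in the target.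

**Step 1**
Reactants: 1 1-(2,4-dihydroxy-6-methoxyphenyl)ethan-1-one
Product: 2 1-[4-(benzyloxy)-2-hydroxy-6-methoxyphenyl]ethan-1-one
Conditions: BnBr (1.05 equiv), K2CO3, acetone, reflux
Reagents that add atoms: benzyl bromide, BrCc1ccccc1
Why: Williamson etherification should be selective for the 4-OH, because the 2-OH is hydrogen-bonded to the acetyl carbonyl and much less nucleophilic.

**Step 2**
Reactants: 2 1-[4-(benzyloxy)-2-hydroxy-6-methoxyphenyl]ethan-1-one; 3 3,4-dimethoxybenzaldehyde
Product: 4 (E)-1-[4-(benzyloxy)-2-hydroxy-6-methoxyphenyl]-3-(3,4-dimethoxyphenyl)prop-2-en-1-one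
Conditions: KOH (aq.), EtOH, rt; HCl work-up
Reagents that add atoms: none
Why: Claisen–Schmidt aldol condensation of the methyl ketone enolate with the non-enolisable aldehyde, followed by E1cB dehydration, should give the thermodynamically preferred E-enone.

**Step 3**
Reactants: 4 (E)-1-[4-(benzyloxy)-2-hydroxy-6-methoxyphenyl]-3-(3,4-dimethoxyphenyl)prop-2-en-1-one
Product: 5 7-(benzyloxy)-2-(3,4-dimethoxyphenyl)-5-methoxy-4H-chromen-4-one
Conditions: I2 (10 mol%), DMSO, 130 °C
Reagents that add atoms: none
Why: The iodine-catalysed oxidative cyclisation of 2'-hydroxychalcones (oxa-Michael closure of ring C, α-iodination and elimination, with DMSO reoxidising HI) is the standard route to flavones and should leave benzyl and methyl ethers intact.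

**Step 4**
Reactants: 5 7-(benzyloxy)-2-(3,4-dimethoxyphenyl)-5-methoxy-4H-chromen-4-one
Product: 6 7-(benzyloxy)-2-(3,4-dimethoxyphenyl)-8-iodo-5-methoxy-4H-chromen-4-one
Conditions: NIS (1.05 equiv), CF3CO2H (cat.), MeCN, 0 °C to rt
Reagents that add atoms: N-iodosuccinimide, O=C1CCC(=O)N1I
Why: Electrophilic aromatic iodination of 5,7-dialkoxyflavones should occur at C8, which is para to the 5-methoxy group and ortho to O7, in preference to the more crowded C6 and the less activated ring B.

**Step 5**
Reactants: 6 7-(benzyloxy)-2-(3,4-dimethoxyphenyl)-8-iodo-5-methoxy-4H-chromen-4-one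
Product: 7 2-(3,4-dimethoxyphenyl)-7-hydroxy-8-iodo-5-methoxy-4H-chromen-4-one
Conditions: BCl3 (2.5 equiv), C6HMe5 (3 equiv), CH2Cl2, −78 °C; H2O quench
Reagents that add atoms: none
Why: Lewis-acid debenzylation with pentamethylbenzene as a non-basic benzyl cation scavenger cleaves aryl benzyl ethers at −78 °C, where the aryl iodide and the methyl ethers, including the 5-OMe next to the carbonyl, should survive.

**Step 6**
Reactants: 7 2-(3,4-dimethoxyphenyl)-7-hydroxy-8-iodo-5-methoxy-4H-chromen-4-one; 8 3-(trimethylsilyl)prop-2-ynoic acid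
Product: 9 2-(3,4-dimethoxyphenyl)-8-iodo-5-methoxy-4-oxo-4H-chromen-7-yl 3-(trimethylsilyl)prop-2-ynoate
Conditions: DCC, DMAP (5 mol%), CH2Cl2, 0 °C
Reagents that add atoms: none
Why: Steglich esterification acylates the only free phenol, and the SiMe3 cap protects the propiolate from conjugate addition and from deprotonation in step 8.

**Step 7**
Reactants: 10 3-phenylisoxazole; 11 di-tert-butylsilyl bis(trifluoromethanesulfonate)
Product: 14 di-tert-butylbis(ethynyloxy)silane, via 5-lithio-3-phenylisoxazole 12 (not isolated), via lithium ethynolate 13 (not isolated)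
Conditions: n-BuLi, THF, −78 to −40 °C; then 11 (0.45 equiv), −78 to 0 °C
Reagents that add atoms: none
Why: C5 lithiation of a 3-substituted isoxazole triggers cycloreversion to the nitrile and the lithium ynolate, and the hard, bulky silyl bis(triflate) should silylate two ynolates on oxygen, as hindered silyl triflates do with substituted ynolates (ynolate O-silylation).

**Step 8**
Reactants: 9 2-(3,4-dimethoxyphenyl)-8-iodo-5-methoxy-4-oxo-4H-chromen-7-yl 3-(trimethylsilyl)prop-2-ynoate; 14 di-tert-butylbis(ethynyloxy)silane
Product: 17 8-({[di-tert-butyl(ethynyloxy)silyl]oxy}ethynyl)-2-(3,4-dimethoxyphenyl)-5-methoxy-4-oxo-4H-chromen-7-yl 3-(trimethylsilyl)prop-2-ynoate, via lithium alkynide 15 (not isolated), via alkynylzinc chloride 16 (not isolated)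
Conditions: 14 (3 equiv), n-BuLi (1.2 equiv), THF, −78 °C; ZnCl2 (1.3 equiv), −78 to 0 °C; then 9, Pd(PPh3)4 (5 mol%), THF, rt
Reagents that add atoms: none
Why: In this Negishi coupling, zerovalent palladium inserts into the C8–I bond and the alkynylzinc chloride, mild enough to spare the aryl ester and ynoate, transmetalates and reductively eliminates as alkoxyethynylzinc reagents do, while the excess of symmetric diyne with limiting base keeps the coupling to one terminus.

**Step 9**
Reactants: 17 8-({[di-tert-butyl(ethynyloxy)silyl]oxy}ethynyl)-2-(3,4-dimethoxyphenyl)-5-methoxy-4-oxo-4H-chromen-7-yl 3-(trimethylsilyl)prop-2-ynoate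
Product: 18 flavone-fused benzo[c]chromen-6-one in which ring D is joined to C8 through C2' and to O7 through the C1' lactone carbonyl, with SiMe3 on C6', H on C5' and a di-tert-butylsilylene bridging the C3' and C4' oxygens
Conditions: RhCl(PPh3)3 (10 mol%), toluene (0.005 M), 60 °C
Reagents that add atoms: none
Why: Proposed new method: monovalent rhodium should bind the ester-tethered 1,7-diyne (silylpropiolate and C8 alkyne), undergo oxidative cyclisation to a rhodacyclopentadiene that forms C1'–C2', insert the silicon-tethered terminal ynol ether to form C3'–C4', and close C5'–C6' by reductive elimination, with aromatisation as the driving force. The closest known reaction type is the rhodium-catalysed intramolecular (2+2+2) cyclotrimerisation of tethered triynes, including 2-alkynylaryl alkynoates that give benzo[c]chromen-6-ones and diynes joined by temporary silicon tethers, and ynol ethers and siloxyalkynes are known benzannulation partners; what is new is a silicon-linked bis(ynol ether) supplying two of the three alkynes. Ring D closes as the six-membered carbocycle of the cycloaddition itself, the six-membered lactone ring closes as the tether ring of the 1,7-diyne when C1'–C2' forms, and the five-membered 1,3,2-dioxasilole ring closes as the tether ring of the 1,6-diyne when C3'–C4' forms. No stereocentre is created. The step needs regiocontrol and intramolecular rather than intermolecular reaction: the two tethers fix the carbonyl on C1' beside the biaryl carbon and the oxygens on C3' and C4', high dilution with the SiMe3 cap and the tert-butyl groups should disfavour oligomerisation, and the neutral, non-acidic catalyst is chosen to spare the acid-labile ynol ethers.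

**Step 10**
Reactants: 18 C6'-silylated silylene lactone
Product: 19 the same lactone with H on C6' (di-tert-butylsilylene, 5-OMe and ring B methyl ethers retained)
Conditions: CF3CO2H/CH2Cl2 (1:1, anhydrous), rt; evaporation
Reagents that add atoms: none
Why: Ipso protodesilylation, an electrophilic aromatic substitution at the silicon-bearing carbon that is assisted by the β-silicon effect and the para oxygen on C3', should remove SiMe3 while anhydrous acid leaves the lactone, silylene and methyl ethers untouched.

**Step 11**
Reactants: 19 C6'-H silylene lactone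
Product: 20 pentahydroxy lactone (the O7–C1' lactone of the target with free 5-OH, ring B catechol and ring D catechol)
Conditions: BBr3 (excess), CH2Cl2, −78 °C to rt; aq. HCl work-up
Reagents that add atoms: none
Why: BBr3 demethylation (complexation, then bromide attack on methyl) cleaves the three aryl methyl ethers and exchanges the aryl silyl ether bonds for borates that hydrolyse on work-up, while aryl lactones of this type tolerate the reagent.

**Step 12**
Reactants: 20 pentahydroxy lactone
Product: 21 2-[2-(3,4-dihydroxyphenyl)-5,7-dihydroxy-4-oxo-4H-chromen-8-yl]-3,4-dihydroxybenzoic acid (target)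
Conditions: LiOH, THF/H2O (degassed, Ar), 0 °C to rt; then 1 M HCl to pH 3, 0 °C
Reagents that add atoms: lithium hydroxide, [Li+].[OH-]
Why: Saponification of the phenolic lactone under exclusion of oxygen and cold acidification should give the free acid, with relactonisation disfavoured by the clash between the C3' oxygen and O1 in the planar lactone.

**Compound list**
1 | 1-(2,4-dihydroxy-6-methoxyphenyl)ethan-1-one | CC(=O)c1c(O)cc(O)cc1OC | starting material
2 | 1-[4-(benzyloxy)-2-hydroxy-6-methoxyphenyl]ethan-1-one | CC(=O)c1c(O)cc(OCc2ccccc2)cc1OC | intermediate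
3 | 3,4-dimethoxybenzaldehyde | COc1ccc(C=O)cc1OC | starting material
4 | (E)-1-[4-(benzyloxy)-2-hydroxy-6-methoxyphenyl]-3-(3,4-dimethoxyphenyl)prop-2-en-1-one | COc1ccc(/C=C/C(=O)c2c(O)cc(OCc3ccccc3)cc2OC)cc1OC | intermediate
5 | 7-(benzyloxy)-2-(3,4-dimethoxyphenyl)-5-methoxy-4H-chromen-4-one | COc1ccc(-c2cc(=O)c3c(OC)cc(OCc4ccccc4)cc3o2)cc1OC | intermediate
6 | 7-(benzyloxy)-2-(3,4-dimethoxyphenyl)-8-iodo-5-methoxy-4H-chromen-4-one | COc1ccc(-c2cc(=O)c3c(OC)cc(OCc4ccccc4)c(I)c3o2)cc1OC | intermediate
7 | 2-(3,4-dimethoxyphenyl)-7-hydroxy-8-iodo-5-methoxy-4H-chromen-4-one | COc1ccc(-c2cc(=O)c3c(OC)cc(O)c(I)c3o2)cc1OC | intermediate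
8 | 3-(trimethylsilyl)prop-2-ynoic acid | C[Si](C)(C)C#CC(=O)O | starting material
9 | 2-(3,4-dimethoxyphenyl)-8-iodo-5-methoxy-4-oxo-4H-chromen-7-yl 3-(trimethylsilyl)prop-2-ynoate | COc1ccc(-c2cc(=O)c3c(OC)cc(OC(=O)C#C[Si](C)(C)C)c(I)c3o2)cc1OC | intermediate
10 | 3-phenylisoxazole | c1ccc(-c2ccon2)cc1 | starting material
11 | di-tert-butylsilyl bis(trifluoromethanesulfonate) | CC(C)(C)[Si](OS(=O)(=O)C(F)(F)F)(OS(=O)(=O)C(F)(F)F)C(C)(C)C | starting material
12 | 5-lithio-3-phenylisoxazole | [Li]c1cc(-c2ccccc2)no1 | intermediate
13 | lithium ethynolate | [Li+].[O-]C#C | intermediate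
14 | di-tert-butylbis(ethynyloxy)silane | C#CO[Si](OC#C)(C(C)(C)C)C(C)(C)C | intermediate
15 | lithium {[di-tert-butyl(ethynyloxy)silyl]oxy}ethynide | [Li+].[C-]#CO[Si](OC#C)(C(C)(C)C)C(C)(C)C | intermediate
16 | chloro({[di-tert-butyl(ethynyloxy)silyl]oxy}ethynyl)zinc | Cl[Zn]C#CO[Si](OC#C)(C(C)(C)C)C(C)(C)C | intermediate
17 | 8-({[di-tert-butyl(ethynyloxy)silyl]oxy}ethynyl)-2-(3,4-dimethoxyphenyl)-5-methoxy-4-oxo-4H-chromen-7-yl 3-(trimethylsilyl)prop-2-ynoate | COc1ccc(-c2cc(=O)c3c(OC)cc(OC(=O)C#C[Si](C)(C)C)c(C#CO[Si](OC#C)(C(C)(C)C)C(C)(C)C)c3o2)cc1OC | intermediate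
18 | flavone-fused benzo[c]chromen-6-one with SiMe3 on C6' and di-tert-butylsilylene on the C3' and C4' oxygens (5-OMe, 3,4-dimethoxyphenyl on C2) | COc1ccc(-c2cc(=O)c3c(OC)cc4oc(=O)c5c([Si](C)(C)C)cc6O[Si](C(C)(C)C)(C(C)(C)C)Oc6c5c4c3o2)cc1OC | intermediate
19 | the same lactone with H on C6' | COc1ccc(-c2cc(=O)c3c(OC)cc4oc(=O)c5ccc6O[Si](C(C)(C)C)(C(C)(C)C)Oc6c5c4c3o2)cc1OC | intermediate
20 | pentahydroxy lactone (O7–C1' lactone of the target) | Oc1ccc(-c2cc(=O)c3c(O)cc4oc(=O)c5ccc(O)c(O)c5c4c3o2)cc1O | intermediate
21 | 2-[2-(3,4-dihydroxyphenyl)-5,7-dihydroxy-4-oxo-4H-chromen-8-yl]-3,4-dihydroxybenzoic acid | O=C(O)c1ccc(O)c(O)c1-c1c(O)cc(O)c2c(=O)cc(-c3ccc(O)c(O)c3)oc12 | target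

**Step count**
Total: 12 steps. Longest linear sequence: 11 steps (steps 1–6 and 8–12); step 7 is a one-step branch.

**Steps most likely to fail**

1. Step 9 (the proposed new method). The electron-rich ynol ethers may be diverted at the metal into ketene-type decomposition or intermolecular oligomerisation faster than the strained O–Si–O tether can close.
   The fallback uses known cross-coupling chemistry and brings ring D in intact. It sets out from iodide 6. Miyaura borylation of methyl 2-bromo-3,4-dimethoxybenzoate (PdCl2(dppf), B2pin2, KOAc, dioxane, 90 °C) would give methyl 3,4-dimethoxy-2-(4,4,5,5-tetramethyl-1,3,2-dioxaborolan-2-yl)benzoate F1. Suzuki–Miyaura coupling of F1 with 6 (Pd(OAc)2, SPhos, K3PO4, toluene/H2O, 100 °C) would give methyl 2-[7-(benzyloxy)-2-(3,4-dimethoxyphenyl)-5-methoxy-4-oxo-4H-chromen-8-yl]-3,4-dimethoxybenzoate F2. BBr3 in CH2Cl2 would then cleave the benzyl and all methyl ethers, and the freed 7-OH would close onto the neighbouring ester. This comes back to the route at lactone 20.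

2. Step 8. Metalation of 14 may be accompanied by attack at silicon or silyl transfer between oxygen and carbon. Coupling at both termini and hydrolysis of the ynol silyl ether during isolation are further risks.
   The fallback avoids strong base and zinc and sets out from 14 and 9. Stannylation of one terminus of 14 with Bu3SnNEt2 (THF, rt, amine removed under vacuum) would give tributyl({[di-tert-butyl(ethynyloxy)silyl]oxy}ethynyl)stannane F3. Stille coupling of F3 with 9 (Pd2(dba)3, AsPh3, THF, 50 °C) comes back to the route at triyne 17.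

3. Step 7. The unhindered parent ynolate may be silylated on carbon to give silylketenes, may add to the benzonitrile co-product, or the cycloreversion may be incomplete at low temperature.
   The fallback makes the ynolate by oxidation instead of fragmentation and sets out from 11. Acetylene and n-BuLi in THF at −78 °C would give lithium acetylide F4. Oxidation with t-BuOOLi (from t-BuOOH and LiN(SiMe3)2, −78 to −20 °C) would give lithium ethynolate 13 free of nitrile. Silylation with 11 comes back to the route at 14.

**Further compounds**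
F1 | step 9 | methyl 3,4-dimethoxy-2-(4,4,5,5-tetramethyl-1,3,2-dioxaborolan-2-yl)benzoate | COC(=O)c1ccc(OC)c(OC)c1B1OC(C)(C)C(C)(C)O1
F2 | step 9 | methyl 2-[7-(benzyloxy)-2-(3,4-dimethoxyphenyl)-5-methoxy-4-oxo-4H-chromen-8-yl]-3,4-dimethoxybenzoate | COC(=O)c1ccc(OC)c(OC)c1-c1c(OCc2ccccc2)cc(OC)c2c(=O)cc(-c3ccc(OC)c(OC)c3)oc12
F3 | step 8 | tributyl({[di-tert-butyl(ethynyloxy)silyl]oxy}ethynyl)stannane | CCCC[Sn](CCCC)(CCCC)C#CO[Si](OC#C)(C(C)(C)C)C(C)(C)C
F4 | step 7 | lithium acetylide | [Li+].[C-]#C
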